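Tuesday's flask held more substrate than partner, and the cedar run, the only earlier run, never tested such a charge.

| flask | substrate | partner | remark | time |
|---|---|---|---|---|
| cedar | 0.20 M | 1.4 M | run made earlier |  |
| Wednesday's | 0.20 M | 0.946 M |  | 20 h |
| Saturday's | 0.40 M | 0.946 M |  | 20 h |
| Monday's | 0.80 M | 0.946 M |  | 20 h |
| Friday's | 1.5 M | 0.946 M |  | 20 h |
| Tuesday's | 3.0 M | 0.946 M |  | 20 h |

cedar run (percent of the substrate charged)

| time / h | target / % |
|---|---|
| 0.500 | 0.1 |
| 1.00 | 0 |
| 2.00 | 0 |
| 4.00 | 2.3 |
| 8.00 | 8.4 |

(readings scatter by 0.5 percentage points)

- [target] (only what is free in solution) at the end for Wednesday's, Saturday's, Monday's, Friday's, Tuesday's, in this order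
- how the row runs (rises, then falls / hardly changes / falls, then rises / rises all the way / falls all the way)

- a reading or a percentage of target counts all its forms, free or not
- the concentration of target that is asked is that of its free form alone
- "hardly changes" means that all values lie within two and a half points (for a concentration: within two and a half percent of the largest)

The cedar readings stayed near zero at first and then reached 2.3% and 8.4%, so I read a lag in them, with target formed through something unseen. I then turned the question round. For the row to rise all the way, Tuesday's would have to show more free target than Friday's, so substrate left unused would have to leave target alone. But the conventions separate free target from target in all its forms, so some bound form exists, and I guessed that leftover substrate held it; no reading showed this.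

I took one partner per substrate turned and defined the excess substrate, c(substrate) charged minus c(partner) charged, the substrate left once partner, the limiting reagent, has gone: 2.05 M for Tuesday's and 0.554 M for Friday's. Monday's charge stood below partner, so the difference came out negative for Monday's and told me nothing about that flask. I therefore committed to a row that rises first and is falling by Friday's.

The forecast gave 0.04 M, 0.08 M, 0.15 M, 0.25 M and 0.4 M, a row that rises all the way, noting “Nothing in the data measures binding of target”.

The flasks gave 0.0287 M, 0.0425 M, 0.0181 M, 3.37 × 10⁻⁴ M and 3.59 × 10⁻⁵ M: the row rises, then falls, turning at 0.46 M, so Monday's had already dropped below Saturday's.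

    substrate + partner → intermediate A (k = 2.70 × 10⁻⁴ L mol⁻¹ s⁻¹)
    partner + intermediate A ⇌ intermediate B (K = 0.160 L mol⁻¹, k = 4.20 × 10⁻⁵ L mol⁻¹ s⁻¹)
    intermediate B → intermediate C (k = 9.00 × 10⁻⁵ s⁻¹)
    intermediate B ⇌ intermediate D (K = 5.20, k = 4.90 × 10⁻⁵ s⁻¹)
    intermediate D → target (k = 1.40 × 10⁻⁴ s⁻¹)
    intermediate C → side product (k = 0.00350 s⁻¹)
    substrate + target ⇌ idle adduct, settled at all times (K = 44.0 L mol⁻¹)

Wednesday's free target stood at its value in part through the undoing of intermediate B into partner and intermediate A together with the time allowed: without that undoing it came to 0.0510 M, and at tenfold time to 0.0673 M, against 0.0287 M. Part of the fall is the tying up of substrate and target as idle adduct: without that step, Tuesday's would hold 0.00329 M of free target, not 3.59 × 10⁻⁵ M. Tuesday's excess, with the binding constant 44 L mol⁻¹, gives a divisor of one plus their product, 91.2, which leaves 3.60 × 10⁻⁵ M free of the 0.00329 M target counted in all forms. Friday's excess gives a divisor of 25.4, so its 0.00881 M of target leaves 3.47 × 10⁻⁴ M free, and Friday's flask held 3.37 × 10⁻⁴ M.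

All runs come from a simulation for an exercise, and the scatter is random.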